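The diarylmethane bond between the bridging CH2 and C1' of the dibromocatechol ring (ring B) is the disconnection on which the route rests. In the target this CH2 sits on C2 of ring A, para to the C5 oxygen and ortho to the CH2OH-bearing C1, while C1' is para to the C4' hydroxyl. A phthalide therefore carries both ring-A carbons: 4-bromo-5,6-dimethoxyphthalide is opened by AlCl3 in a Friedel–Crafts alkylation of 2-bromo-6-methoxyphenol, which forms the diarylmethane bond para to the phenol OH and releases the carboxyl group in one operation. Bromination para to the ring-B methoxy group, borane reduction and BBr3 demethylation should then give the target.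

Key step: step 2

Remark: the target has no stereocentre and is achiral, so no step needs stereocontrol. Locants used for the target: ring A = C1 (CH2OH), C2 (bridging CH2), C3 (Br), C4 and C5 (OH), C6 (H); ring B = C1' (bridging CH2), C2' and C3' (Br), C4' and C5' (OH), C6' (H).

Step 1
Reactants: 1 3-bromo-4,5-dimethoxybenzoic acid
Product: 3 4-bromo-5,6-dimethoxyisobenzofuran-1(3H)-one, via hydroxymethyl acid 2 (not isolated)
Conditions: (CH2O)n, conc. HCl, AcOH, 85 °C
Reagents that add atoms: formaldehyde (used as paraformaldehyde), C=O
Why: Acid-mediated hydroxymethylation (Blanc-type electrophilic aromatic substitution) should occur at C2 of 1, the position para to the coplanar 5-methoxy group and the site that 5-bromoveratryl compounds use in ring bromination, and the ortho-hydroxymethyl acid 2 should lactonize in the flask, as in the conversion of veratric acid into 5,6-dimethoxyphthalide.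

Step 2
Reactants: 3 4-bromo-5,6-dimethoxyisobenzofuran-1(3H)-one; 4 2-bromo-6-methoxyphenol
Product: 5 3-bromo-2-[(3-bromo-4-hydroxy-5-methoxyphenyl)methyl]-4,5-dimethoxybenzoic acid
Conditions: AlCl3 (3 equiv), ClCH2CH2Cl, 0 → 50 °C; then aq. HCl
Reagents that add atoms: none
Why: AlCl3 binds the lactone carbonyl oxygen of 3 and the C3–O (alkyl–oxygen) bond ionizes to a benzylic cation, stabilized by the para methoxy group at C6 as an O-methyl para-quinone-methide cation and with the aluminium carboxylate as internal leaving group; the aluminium phenoxide of 4 attacks this cation through C4 and rearomatizes. The closest known reaction type is the Friedel–Crafts alkylation of arenes by lactones with AlCl3 (phthalide to 2-benzylbenzoic acids, γ-butyrolactone to 4-arylbutanoic acids). No ring is closed; the lactone ring is opened, which sets free the carboxyl group that later becomes the CH2OH. No stereocentre is formed. The step needs alkylation and not acylation, which the cation-stabilizing C6 methoxy group and the known alkyl–oxygen mode of lactone/AlCl3 reactions should secure. It also needs attack para to the phenol OH, which is secured because both ortho positions of 4 carry Br and OMe, so that C4 is the only free position conjugated to the phenol oxygen.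

Step 3
Reactants: 5 3-bromo-2-[(3-bromo-4-hydroxy-5-methoxyphenyl)methyl]-4,5-dimethoxybenzoic acid
Product: 6 3-bromo-2-[(2,3-dibromo-4-hydroxy-5-methoxyphenyl)methyl]-4,5-dimethoxybenzoic acid
Conditions: Br2 (1.05 equiv), AcOH, rt
Reagents that add atoms: bromine, BrBr
Why: Electrophilic aromatic bromination should take place on the phenol ring at the free position para to its methoxy group (C2' of the target), the site that 5-bromovanillin uses on the way to 5,6-dibromovanillin, while the benzoic acid ring is deactivated by CO2H and Br.

Step 4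
Reactants: 6 3-bromo-2-[(2,3-dibromo-4-hydroxy-5-methoxyphenyl)methyl]-4,5-dimethoxybenzoic acid
Product: 7 [3-bromo-2-[(2,3-dibromo-4-hydroxy-5-methoxyphenyl)methyl]-4,5-dimethoxyphenyl]methanol
Conditions: BH3·THF (4 equiv), THF, 0 °C → rt; then aq. NH4Cl
Reagents that add atoms: none
Why: Borane reduction of a carboxylic acid through its acyloxyborane is chemoselective and should leave the aryl bromides, the methyl ethers and the phenol (a borate until work-up) untouched.

Step 5
Reactants: 7 [3-bromo-2-[(2,3-dibromo-4-hydroxy-5-methoxyphenyl)methyl]-4,5-dimethoxyphenyl]methanol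
Product: 9 3-bromo-4-[(2,3-dibromo-4,5-dihydroxyphenyl)methyl]-5-(hydroxymethyl)benzene-1,2-diol, via benzylic bromide 8 (not isolated)
Conditions: BBr3 (8 equiv), CH2Cl2, −78 °C → rt; then H2O–THF, rt
Reagents that add atoms: water, O (benzylic OH of 9); boron tribromide, BrB(Br)Br (benzylic Br of intermediate 8 only)
Why: BBr3 ether cleavage should remove the three aryl methyl groups and turn the benzylic alcohol into bromide 8, and this bromide, which is para to the freed C4 hydroxyl, should hydrolyze in aqueous THF through a para-quinone methide to the benzylic alcohol, as is known for lanosol-type benzylic bromides.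

Compound list
1 | 3-bromo-4,5-dimethoxybenzoic acid | COc1cc(C(=O)O)cc(Br)c1OC | starting material
2 | 3-bromo-2-(hydroxymethyl)-4,5-dimethoxybenzoic acid | COc1cc(C(=O)O)c(CO)c(Br)c1OC | intermediate (not isolated)
3 | 4-bromo-5,6-dimethoxyisobenzofuran-1(3H)-one (4-bromo-5,6-dimethoxyphthalide) | COc1cc2C(=O)OCc2c(Br)c1OC | intermediate
4 | 2-bromo-6-methoxyphenol | COc1cccc(Br)c1O | starting material
5 | 3-bromo-2-[(3-bromo-4-hydroxy-5-methoxyphenyl)methyl]-4,5-dimethoxybenzoic acid | COc1cc(C(=O)O)c(Cc2cc(Br)c(O)c(OC)c2)c(Br)c1OC | intermediate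
6 | 3-bromo-2-[(2,3-dibromo-4-hydroxy-5-methoxyphenyl)methyl]-4,5-dimethoxybenzoic acid | COc1cc(C(=O)O)c(Cc2cc(OC)c(O)c(Br)c2Br)c(Br)c1OC | intermediate
7 | [3-bromo-2-[(2,3-dibromo-4-hydroxy-5-methoxyphenyl)methyl]-4,5-dimethoxyphenyl]methanol | COc1cc(CO)c(Cc2cc(OC)c(O)c(Br)c2Br)c(Br)c1OC | intermediate
8 | 3-bromo-5-(bromomethyl)-4-[(2,3-dibromo-4,5-dihydroxyphenyl)methyl]benzene-1,2-diol | Oc1cc(CBr)c(Cc2cc(O)c(O)c(Br)c2Br)c(Br)c1O | intermediate (not isolated)
9 | 3-bromo-4-[(2,3-dibromo-4,5-dihydroxyphenyl)methyl]-5-(hydroxymethyl)benzene-1,2-diol | OCc1cc(O)c(O)c(Br)c1Cc1cc(O)c(O)c(Br)c1Br | target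

Total step count: 5
Longest linear sequence: 5 steps (1 → 3 → 5 → 6 → 7 → 9; phenol 4 enters in step 2)

Steps most likely to fail

Step 2. The lactone may not ionize fast enough, so that the Lewis acid cleaves aryl methyl ethers or only acylates the phenol oxygen reversibly before any alkylation takes place. The fallback sets out from 3 and comes back at 5; it raises the electrophile to the oxocarbenium level. Radical bromination of 3 at the lactone CH2 (NBS, AIBN, PhCF3, reflux) should give racemic 3,4-dibromo-5,6-dimethoxyisobenzofuran-1(3H)-one F1. Hydrolysis (H2O–dioxane, reflux) should give racemic 4-bromo-3-hydroxy-5,6-dimethoxyisobenzofuran-1(3H)-one F2. Acid condensation of this hydroxyphthalide with phenol 4 (TFA, rt), a well-established reaction of 3-hydroxyphthalides with phenols, should give racemic 4-bromo-3-(3-bromo-4-hydroxy-5-methoxyphenyl)-5,6-dimethoxyisobenzofuran-1(3H)-one F3. Ionic hydrogenation of its doubly benzylic C–O bond (Et3SiH, TFA, 50 °C) should open the lactone to acid 5.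

Step 3. Site selectivity may be lost between the two open positions of the phenol ring, or ipso attack para to the phenol OH may lead to debenzylation or benzylic oxidation. The fallback sets out from 3 and comes back at 6; it puts both ring-B bromines in place before the coupling. Purchased 5-bromovanillin F4 should be brominated (Br2, Fe, NaOAc, AcOH) to 2,3-dibromo-4-hydroxy-5-methoxybenzaldehyde F5. Pinnick oxidation (NaClO2, NaH2PO4, 2-methyl-2-butene, t-BuOH–H2O) should give 2,3-dibromo-4-hydroxy-5-methoxybenzoic acid F6. Silver-catalysed protodecarboxylation of this ortho-bromo acid (Ag2CO3 cat., AcOH, DMSO, 120 °C) should give 2,3-dibromo-6-methoxyphenol F7. Its alkylation by 3 under the conditions of step 2, again para to the OH, should give 6 directly.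

Step 1. The substitution may be sluggish on a ring deactivated by CO2H and Br, or may take place at C6 ortho to the methoxy group. The fallback sets out from 1 and comes back at 3; it uses C–H acidity in place of ring nucleophilicity. Fischer esterification (MeOH, H2SO4, reflux) should give methyl 3-bromo-4,5-dimethoxybenzoate F8. Directed magnesiation at the C2–H flanked by the ester and the bromine (TMPMgCl·LiCl, THF, 0 °C), followed by DMF, should give methyl 3-bromo-2-formyl-4,5-dimethoxybenzoate F9. Reduction of the aldehyde (NaBH4, MeOH, 0 °C → rt) should be followed by lactonization of the alkoxide to 3.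

Further compounds
F1 | step 2 | 3,4-dibromo-5,6-dimethoxyisobenzofuran-1(3H)-one (racemic) | COc1cc2C(=O)OC(Br)c2c(Br)c1OC
F2 | step 2 | 4-bromo-3-hydroxy-5,6-dimethoxyisobenzofuran-1(3H)-one (racemic) | COc1cc2C(=O)OC(O)c2c(Br)c1OC
F3 | step 2 | 4-bromo-3-(3-bromo-4-hydroxy-5-methoxyphenyl)-5,6-dimethoxyisobenzofuran-1(3H)-one (racemic) | COc1cc2C(=O)OC(c3cc(Br)c(O)c(OC)c3)c2c(Br)c1OC
F4 | step 3 | 5-bromovanillin (3-bromo-4-hydroxy-5-methoxybenzaldehyde, purchased) | COc1cc(C=O)cc(Br)c1O
F5 | step 3 | 2,3-dibromo-4-hydroxy-5-methoxybenzaldehyde | COc1cc(C=O)c(Br)c(Br)c1O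
F6 | step 3 | 2,3-dibromo-4-hydroxy-5-methoxybenzoic acid | COc1cc(C(=O)O)c(Br)c(Br)c1O
F7 | step 3 | 2,3-dibromo-6-methoxyphenol | COc1ccc(Br)c(Br)c1O
F8 | step 1 | methyl 3-bromo-4,5-dimethoxybenzoate | COC(=O)c1cc(OC)c(OC)c(Br)c1
F9 | step 1 | methyl 3-bromo-2-formyl-4,5-dimethoxybenzoate | COC(=O)c1cc(OC)c(OC)c(Br)c1C=O
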